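**Retrosynthetic overview**
1. Labels: phenanthrene ring A (OMe) and ring B (Cl, OH); ring C is the chlorophenol on A; ring D is the phenol on B. Phenanthrene numbering C1–C10a is used.
2. Key disconnection, made last: the bay-region biaryl bond C4 (ring B)–C ortho (ring D) is cut back to two C–H bonds. Forward, an intramolecular oxidative phenol–phenanthrol coupling dearomatises both rings to dienones, closes the 12-membered ring and re-aromatises.
3. Central phenanthrene ring: cut C4a–C4b. Forward, a 6π photocyclisation of an A=B stilbene whose ring B carries a sacrificial chlorine on the closure carbon, so loss of HCl fixes the regiochemistry.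
4. Open chain: the stilbene comes from methylenation and Heck coupling, the A–C axis from Suzuki coupling. The C–D ethano bridge comes from B-alkyl Suzuki coupling on a 1,2,3-trihalogenated ring C, made by lithiation between Br and Cl.
5. Ring order: the four benzene rings are bought. The central phenanthrene ring is formed first (step 7), the macrocycle last (step 8).

Assumption: the target SMILES has no stereodescriptor and the molecule has no stereocentre, so the constitution as drawn is the goal; the biaryl axes and bay-region twist form without control and, if configurationally stable, the enantiomers would be separated on a chiral phase.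

**Step 1**
Reactants: 1 2-bromo-4-chlorophenol
Product: 2 2-bromo-4-chloro-1-(methoxymethoxy)benzene
Conditions: MOMCl, i-Pr2NEt, CH2Cl2, 0 °C to rt
Reagents that add atoms: chloromethyl methyl ether (MOMCl), COCCl
Why: Williamson-type O-alkylation (MOM acetal protection) removes the acidic OH so that ring C can be lithiated, and later keeps this phenol out of the oxidative coupling; no stereocentre is formed.

**Step 2**
Reactants: 2 2-bromo-4-chloro-1-(methoxymethoxy)benzene
Product: 4 2-bromo-4-chloro-3-iodo-1-(methoxymethoxy)benzene, via aryllithium 3 (not isolated)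
Conditions: LiN(i-Pr)2 (1.1 equiv, commercial solution), THF, −78 °C, 1 h; then I2, THF, −78 °C to rt
Reagents that add atoms: iodine, II
Why: Deprotonative lithiation and iodine quench: the ring proton flanked by Br and Cl is by far the most acidic, the amide base does not exchange bromine at −78 °C, the 2,6-dihaloaryl anion is already the thermodynamic sink so no halogen dance follows, and ring C ends up with three halogens of graded reactivity.

**Step 3**
Reactants: 4 2-bromo-4-chloro-3-iodo-1-(methoxymethoxy)benzene; 5 4-acetoxystyrene (commodity monomer)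
Product: 8 4-{2-[2-bromo-6-chloro-3-(methoxymethoxy)phenyl]ethyl}phenol, via alkyl-9-BBN adduct 6 (not isolated), via coupled aryl acetate 7 (not isolated)
Conditions: 5, 9-BBN-H (1.05 equiv), THF, rt; then 4, PdCl2(dppf) (5 mol %), 3 M aq NaOH, THF, 50 °C; mild acidic work-up
Reagents that add atoms: none
Why: Anti-Markovnikov hydroboration followed by B-alkyl Suzuki–Miyaura coupling: zerovalent palladium inserts into C–I far faster than into the neighbouring C–Br or C–Cl, so the ethano bridge is installed at its final oxidation level in one flask, and the hydroxide that activates the borane also saponifies the acetate.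

**Step 4**
Reactants: 8 4-{2-[2-bromo-6-chloro-3-(methoxymethoxy)phenyl]ethyl}phenol; 9 (4-formyl-2-methoxyphenyl)boronic acid
Product: 10 3'-chloro-2'-[2-(4-hydroxyphenyl)ethyl]-2-methoxy-6'-(methoxymethoxy)biphenyl-4-carbaldehyde
Conditions: Pd(PPh3)4 (5 mol %), K3PO4 (3 equiv), DME/H2O 4:1, 85 °C
Reagents that add atoms: none
Why: Suzuki–Miyaura biaryl coupling: Pd(PPh3)4 inserts into the remaining C–Br but leaves the electron-rich, hindered C–Cl alone, phosphate is strong enough for a tri-ortho-substituted biaryl yet spares the aldehyde, and the axis forms without control (see assumption).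

**Step 5**
Reactants: 10 3'-chloro-2'-[2-(4-hydroxyphenyl)ethyl]-2-methoxy-6'-(methoxymethoxy)biphenyl-4-carbaldehyde
Product: 11 4-{2-[3-chloro-4'-ethenyl-2'-methoxy-6-(methoxymethoxy)biphenyl-2-yl]ethyl}phenol
Conditions: Ph3PCH3Br, KOt-Bu (2.4 equiv each), THF, 0 °C to rt
Reagents that add atoms: methyltriphenylphosphonium bromide, C[P+](c1ccccc1)(c1ccccc1)c1ccccc1.[Br-]
Why: Wittig methylenation of the only carbonyl group; one extra equivalent of ylide is spent on the phenol, which is recovered on work-up.

**Step 6**
Reactants: 11 4-{2-[3-chloro-4'-ethenyl-2'-methoxy-6-(methoxymethoxy)biphenyl-2-yl]ethyl}phenol; 12 4-bromo-2,5-dichlorophenol (bulk agrochemical phenol)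
Product: 13 2,5-dichloro-4-[(E)-2-{3'-chloro-2'-[2-(4-hydroxyphenyl)ethyl]-2-methoxy-6'-(methoxymethoxy)biphenyl-4-yl}ethenyl]phenol
Conditions: Pd(OAc)2 (5 mol %), P(o-tol)3 (12 mol %), Et3N, DMF, 100 °C
Reagents that add atoms: none
Why: Mizoroki–Heck arylation of the terminal styrene at C–Br (the C–Cl bonds are inert to this catalyst) gives the E-stilbene by syn insertion and syn β-hydride elimination, and the free phenols are tolerated.

**Step 7**
Reactants: 13 2,5-dichloro-4-[(E)-2-{3'-chloro-2'-[2-(4-hydroxyphenyl)ethyl]-2-methoxy-6'-(methoxymethoxy)biphenyl-4-yl}ethenyl]phenol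
Product: 16 2-chloro-6-{3-chloro-2-[2-(4-hydroxyphenyl)ethyl]-6-(methoxymethoxy)phenyl}-7-methoxyphenanthren-3-ol, via Z-stilbene 14 (not isolated), via chloro-dihydrophenanthrene 15 (not isolated)
Conditions: hν (300 nm), propylene oxide (20 equiv), degassed MeCN (1 mM), Ar, rt
Reagents that add atoms: none
Why: Eliminative Mallory-type photocyclisation: light equilibrates E and Z, the Z-isomer closes by conrotatory 6π electrocyclisation that dearomatises rings A and B, and without oxidant only closure onto the chlorine-bearing carbon can go on (anti loss of HCl from 15), which fixes the ring B regiochemistry, while the methoxy group buttressed by ring C keeps ring A from closing at C8; the two sp3 centres are transient.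

**Step 8 (key step)**
Reactants: 16 2-chloro-6-{3-chloro-2-[2-(4-hydroxyphenyl)ethyl]-6-(methoxymethoxy)phenyl}-7-methoxyphenanthren-3-ol
Product: 18 ring C O-methoxymethyl ether of the target macrocycle, via bis-dienone tautomer 17 (not isolated)
Conditions: [Cu(OH)(TMEDA)]2Cl2 (20 mol %), O2 (1 atm), MeCN, rt; 16 added by syringe pump over 12 h, final 1 mM
Reagents that add atoms: none
Why: Aerobic copper–amine oxidative phenol coupling: the divalent-copper phenanthrolate is oxidised to a radical with its spin density at C4 (C2 is blocked by Cl), the tethered ring D phenolate attacks through an ortho carbon from the face over which the ethano chain already holds it, both rings are thereby dearomatised to bis-dienone 17, whose double tautomerisation restores aromaticity and makes the ring closure irreversible, slow addition suppresses dimerisation, and no stereocentre survives.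

**Step 9**
Reactants: 18 ring C O-methoxymethyl ether of the target macrocycle
Product: 19 target CNP0310669.0
Conditions: HCl (1.25 M in MeOH), THF, 40 °C
Reagents that add atoms: none
Why: Acid-catalysed acetal exchange (MOM solvolysis) frees the last phenol; the aryl methyl ether, the aryl chlorides and the biaryl bonds are inert to dilute methanolic HCl.

**Compound list**
1 | 2-bromo-4-chlorophenol | Oc1ccc(Cl)cc1Br | starting material
2 | 2-bromo-4-chloro-1-(methoxymethoxy)benzene | COCOc1ccc(Cl)cc1Br | intermediate
3 | [2-bromo-6-chloro-3-(methoxymethoxy)phenyl]lithium | COCOc1ccc(Cl)c([Li])c1Br | intermediate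
4 | 2-bromo-4-chloro-3-iodo-1-(methoxymethoxy)benzene | COCOc1ccc(Cl)c(I)c1Br | intermediate
5 | 4-acetoxystyrene (4-ethenylphenyl acetate) | CC(=O)Oc1ccc(C=C)cc1 | starting material
6 | 4-[2-(9-borabicyclo[3.3.1]nonan-9-yl)ethyl]phenyl acetate | CC(=O)Oc1ccc(CCB2C3CCCC2CCC3)cc1 | intermediate
7 | 4-{2-[2-bromo-6-chloro-3-(methoxymethoxy)phenyl]ethyl}phenyl acetate | COCOc1ccc(Cl)c(CCc2ccc(OC(C)=O)cc2)c1Br | intermediate
8 | 4-{2-[2-bromo-6-chloro-3-(methoxymethoxy)phenyl]ethyl}phenol | COCOc1ccc(Cl)c(CCc2ccc(O)cc2)c1Br | intermediate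
9 | (4-formyl-2-methoxyphenyl)boronic acid | COc1cc(C=O)ccc1B(O)O | starting material
10 | 3'-chloro-2'-[2-(4-hydroxyphenyl)ethyl]-2-methoxy-6'-(methoxymethoxy)biphenyl-4-carbaldehyde | COc1cc(C=O)ccc1-c1c(OCOC)ccc(Cl)c1CCc1ccc(O)cc1 | intermediate
11 | 4-{2-[3-chloro-4'-ethenyl-2'-methoxy-6-(methoxymethoxy)biphenyl-2-yl]ethyl}phenol | COc1cc(C=C)ccc1-c1c(OCOC)ccc(Cl)c1CCc1ccc(O)cc1 | intermediate
12 | 4-bromo-2,5-dichlorophenol | Oc1cc(Cl)c(Br)cc1Cl | starting material
13 | 2,5-dichloro-4-[(E)-2-{3'-chloro-2'-[2-(4-hydroxyphenyl)ethyl]-2-methoxy-6'-(methoxymethoxy)biphenyl-4-yl}ethenyl]phenol | COc1cc(/C=C/c2cc(Cl)c(O)cc2Cl)ccc1-c1c(OCOC)ccc(Cl)c1CCc1ccc(O)cc1 | intermediate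
14 | Z-isomer of 13 | COc1cc(/C=C\c2cc(Cl)c(O)cc2Cl)ccc1-c1c(OCOC)ccc(Cl)c1CCc1ccc(O)cc1 | intermediate
15 | trans-2,4a-dichloro-4a,4b-dihydro analogue of 16 (4a-Cl and 4b-H anti; racemic, relative configuration shown) | COC1=CC2=CC=C3C=C(Cl)C(O)=C[C@]3(Cl)[C@H]2C=C1c1c(OCOC)ccc(Cl)c1CCc1ccc(O)cc1 | intermediate
16 | 2-chloro-6-{3-chloro-2-[2-(4-hydroxyphenyl)ethyl]-6-(methoxymethoxy)phenyl}-7-methoxyphenanthren-3-ol | COc1cc2ccc3cc(Cl)c(O)cc3c2cc1-c1c(OCOC)ccc(Cl)c1CCc1ccc(O)cc1 | intermediate
17 | macrocyclic bis-dienone: 18 with phenanthrene C4 and the bonded ring D carbon as sp3 CH and both adjacent C–O groups as ketones (transient centres, configuration undefined) | COc1cc2ccc3C=C(Cl)C(=O)C4c3c2cc1-c1c(OCOC)ccc(Cl)c1CCC1=CC4C(=O)C=C1 | intermediate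
18 | target macrocycle with the ring C phenol as its methoxymethyl ether | COc1cc2ccc3cc(Cl)c(O)c4c3c2cc1-c1c(OCOC)ccc(Cl)c1CCc1ccc(O)c-4c1 | intermediate
19 | CNP0310669.0 | COc1cc2ccc3cc(Cl)c(O)c4c3c2cc1-c1c(O)ccc(Cl)c1CCc1ccc(O)c-4c1 | target

**Total step count:** 9. **Longest linear sequence:** 9 steps (1 to 19).

**Steps most likely to fail**

Step 8 (oxidative macrocyclisation). The risks are dimerisation, C–O coupling and over-oxidation of the biphenol. The fallback gives up the C–H/C–H coupling for a halide-based ring closure.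
- It sets out from 16. NIS (2.1 equiv) with catalytic TsOH in MeCN at 0 °C iodinates the two most activated positions, phenanthrene C4 and one ortho carbon of ring D. This gives 2-chloro-6-{3-chloro-2-[2-(4-hydroxy-3-iodophenyl)ethyl]-6-(methoxymethoxy)phenyl}-4-iodo-7-methoxyphenanthren-3-ol F1.
- PdCl2(dppf), B2pin2 (1.1 equiv) and K2CO3 in DMSO at 80 °C and 2 mM then borylate one iodide and close the ring by intramolecular Suzuki–Miyaura coupling. This comes back to the route at 18.

Step 3 (B-alkyl coupling at an iodide flanked by Br and Cl). The risks are slow transmetalation, β-hydride elimination and attack on C–Br. The fallback replaces the sp3–sp2 coupling by an sp–sp2 coupling plus reduction.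
- It sets out from 4. Sonogashira coupling with commercial 4-ethynylphenyl acetate (PdCl2(PPh3)2, CuI, Et3N, THF, rt) uses a linear alkyne that is little affected by the flanking halogens. It gives 4-{[2-bromo-6-chloro-3-(methoxymethoxy)phenyl]ethynyl}phenyl acetate F2.
- Diimide (TsNHNH2, NaOAc, aqueous DME, reflux) touches neither C–Br nor C–Cl. It reduces F2 through 4-{(Z)-2-[2-bromo-6-chloro-3-(methoxymethoxy)phenyl]ethenyl}phenyl acetate F3 to acetate 7, now isolated.
- K2CO3 in MeOH cleaves the ester, coming back to the route at 8.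

Step 7 (eliminative photocyclisation). The risks are sluggish closure onto the substituted carbon and photodechlorination elsewhere. The fallback changes both the building block and the way aromaticity is restored.
- It sets out from 11. Heck coupling with 4-bromo-2-chlorophenol under the step 6 conditions gives 2-chloro-4-[(E)-2-{3'-chloro-2'-[2-(4-hydroxyphenyl)ethyl]-2-methoxy-6'-(methoxymethoxy)biphenyl-4-yl}ethenyl]phenol F4, which lacks the sacrificial chlorine.
- Irradiation (Pyrex-filtered medium-pressure Hg lamp) with I2 (1.1 equiv) and propylene oxide in degassed toluene passes through the Z-isomer of that stilbene F5 and the trans-4a,4b-dihydrophenanthrene F6, which iodine dehydrogenates.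
- The regioisomer with chlorine in the bay is removed by chromatography, and the route is rejoined at 16.

**Further compounds**
F1 | step 8 | 2-chloro-6-{3-chloro-2-[2-(4-hydroxy-3-iodophenyl)ethyl]-6-(methoxymethoxy)phenyl}-4-iodo-7-methoxyphenanthren-3-ol | COc1cc2ccc3cc(Cl)c(O)c(I)c3c2cc1-c1c(OCOC)ccc(Cl)c1CCc1ccc(O)c(I)c1
F2 | step 3 | 4-{[2-bromo-6-chloro-3-(methoxymethoxy)phenyl]ethynyl}phenyl acetate | COCOc1ccc(Cl)c(C#Cc2ccc(OC(C)=O)cc2)c1Br
F3 | step 3 | 4-{(Z)-2-[2-bromo-6-chloro-3-(methoxymethoxy)phenyl]ethenyl}phenyl acetate | COCOc1ccc(Cl)c(/C=C\c2ccc(OC(C)=O)cc2)c1Br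
F4 | step 7 | 2-chloro-4-[(E)-2-{3'-chloro-2'-[2-(4-hydroxyphenyl)ethyl]-2-methoxy-6'-(methoxymethoxy)biphenyl-4-yl}ethenyl]phenol | COc1cc(/C=C/c2ccc(O)c(Cl)c2)ccc1-c1c(OCOC)ccc(Cl)c1CCc1ccc(O)cc1
F5 | step 7 | Z-isomer of F4 | COc1cc(/C=C\c2ccc(O)c(Cl)c2)ccc1-c1c(OCOC)ccc(Cl)c1CCc1ccc(O)cc1
F6 | step 7 | trans-4a,4b-dihydro analogue of 16 (racemic, relative configuration shown) | COC1=CC2=CC=C3C=C(Cl)C(O)=C[C@@H]3[C@H]2C=C1c1c(OCOC)ccc(Cl)c1CCc1ccc(O)cc1
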